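## Structural features

The target is numbered as a lignan: ring A = C1–C6, the chain C7, C8, C8', C7', and ring C = C1'–C6'. Ring A is a 3,4,5-trimethoxy arene; ring B is a seven-membered carbocycle (C1, C2, C1', C7', C8', C8, C7) fused to A through C1–C2; ring C is a 3',5'-dimethoxycyclohexa-2',5'-dien-4'-one joined to B only through the spiro carbon C1'. Three contiguous stereocentres sit on ring B: C7 (R, benzylic benzoate), C8 (S, methyl) and C8' (R, methyl). They are all-trans around the ring, which is an all-syn triad in the open chain; C1' is quaternary but not stereogenic because ring C is symmetric. Fragile groups are the benzylic benzoate (ionisation on the electron-rich arene; cleavage by hydroxide, alkoxide or hydride), the cross-conjugated dienone with its two enol ethers (acid, nucleophiles, reductants) and the electron-rich arene (oxidants, electrophiles). The real difficulty is the fully substituted C1': it is benzylic to an arene with an ortho methoxy group, shared by two rings, and should be made without phenol oxidation; a second difficulty is placing the C7 oxygen syn to the C8 methyl. Ring C contains the pattern C1'(quaternary)–C2'H=C3'(OMe)–C4'(=O) of a 4,4-disubstituted 2-methoxycyclohexenone. C2' can therefore be traced to a formyl carbon on C1' of ring B and C3'–C6' to a four-carbon methoxy vinyl ketone; this is what the key step uses, and the symmetry of ring C makes the configuration created at C1' irrelevant.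

## Logic of the disconnections

30 ⇒ 29. Cut: the O–CH3 bond at C5'. Reason: the second enol ether is installed last, when nothing further has to be done on ring C. Gain: the two halves of ring C become different, so the C5' oxygen can be introduced stepwise. Demand: O- rather than C-methylation, with a base that spares the benzoate.

29 ⇒ 27 ⇒ 25. Cut: the C5'–O bond, after lowering the oxidation level at C5'/C6'. Reason: 25 has a single enolisable position (C5'), so oxygenation cannot go astray. Gain: one oxygen and one unsaturation are removed and the annulation product is reached. Demand: enolate formation next to a benzoate, and oxidation of the acyloin without C–C cleavage.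

25 ⇒ 19 + 22 (key disconnection). Cut: C1'–C6' and C2'=C3'. Reason: 25 is the Robinson retron with C1' as the 4,4-disubstituted carbon. Gain: ring C and the quaternary centre disappear, leaving a ring B aldehyde with all three stereocentres and a C4 enone. Demand: the enamine must add at the hindered C1', the aldol must close through C3', and the medium must not cleave the benzoate.

22 ⇒ 21 ⇒ 20. Cut: the carbonyl–vinyl C–C bond, then the amide C–N bond. Reason: the polymerisable enone is made fresh from a stable amide. Demand: the liberated hydroxylamine must not add to the enone.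

19 ⇒ 18 ⇒ 16. No skeletal bond is cut; the formyl carbon is traced to the terminal carbon of an exocyclic alkene on C1'. Reason: an ester or nitrile on C1' would have to be reduced beside the C7 benzoate, and would make every ring B intermediate a pair of C1' epimers while C7 is created. Gain: C1' is sp2 at the ring-closure stage and the benzoate can be in place from the start. Demand: anti-Markovnikov hydration and oxidations that do not hydrolyse the ester.

16 ⇒ 15. Cut: C2–C1' (opens ring B). Reason: C2 lies ortho/para to methoxy groups, so it is the natural site for a halogen, and a 7-exo Heck closure delivers the future formyl carbon as the exocyclic CH2. Gain: an acyclic chain carrying all three stereocentres. Demand: exo over endo closure, no migration of the new double bond, oxidative addition at a hindered electron-rich bromide.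

15 ⇒ 12 + 10. Cut: C1–C7 and the benzoate C–O bond. Reason: C7 is a carbinol next to an α-methyl stereocentre, and Felkin–Anh addition of an aryl nucleophile to the aldehyde gives the required syn relationship directly. Gain: the arene and a small chiral aldehyde are separated. Demand: metalation at C1 and not C2, and useful facial selectivity.

12 ⇒ 11. Cut: C2–Br. Demand: bromination at the position flanked by iodine and methoxy, the only strongly activated free site.

10 ⇒ 9 ⇒ 8. Cut: the C7'–C1' bond (sp3–sp2), after raising C7 to the ester level. Reason: the allyl terminus is a primary iodide plus a vinyl nucleophile. Gain: a C4 unit with differentiated ends. Demand: no enolisation of the ester during coupling.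

8 ⇒ 6. Cut: C7'–I, reconnecting C7' to the carboxyl oxygen. Reason: 6 is the natural form in which the two ends of the dimethyl C4 unit differ (C=O against CH2–O). Demand: cleavage at the alkyl–oxygen bond only.

6 ⇒ 4 ⇒ 1 + 2. Cut: C8–C8', after reopening the ring to the imide ester. Reason: each methyl-bearing centre then comes from an independent, reliable element: auxiliary face control for C8', SN2 inversion of a lactate for C8. Gain: two commercial three-carbon pieces. Demand: substitution rather than elimination at the secondary triflate, and reduction of the imide in the presence of the ester.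

## Other disconnections considered

Alternative 1: The cut is through C1–C7 and C7–C8, with C7 supplied as carbon monoxide. The precursor is aryl triflate A1, which already carries the masked ring C (a 3',5'-dimethoxycyclohexa-2',5'-diene, C4' still CH2) on the quaternary C1', together with a (2R)-2-methylbut-3-enyl chain. Under Pd(OAc)2/1,3-bis(diphenylphosphino)propane and CO, the aroyl palladium species adds to the inner vinyl carbon C8 and β-hydride elimination gives α-methylene ketone A2.
- In its favour: two C–C bonds, ring B and the C7 carbonyl arise in one catalytic step from a C1 feedstock, and only C8' has to be brought in.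
- Against it here: oxidative addition must occur at a triflate ortho to a quaternary carbon; direct 6-exo Heck closure without CO uptake competes; the acid-labile bis-enol ether must survive. Three selectivity problems remain on the closed ring: hydrogenation of the methylidene to the 8S methyl, reduction of C7 from the correct face, and oxidation of C4' to the dienone. The quaternary carbon must also be built before ring B, at an intermolecular stage.
- Comparison: for building ring B itself the alternative is the better plan (one step against steps 7 and 8). On late oxidation of ring C the two are equal (C4' there, C5' here). The chosen plan is stronger in that C8 and C8' are fixed before any ring exists and the quaternary centre is made last by an annulation whose regiochemistry is set by ring size. On C7 neither has a decisive advantage: one relies on ring-face control, the other on Felkin–Anh control.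

Alternative 2: The cut removes both C–CH3 bonds. Achiral enone A3 (C8=C8' conjugated to the C7 aryl ketone, ring C masked as above) takes up Me2Zn at C8' under Cu(OTf)2 and a chiral phosphoramidite. The zinc enolate is then methylated at C8 with iodomethane, anti to the new methyl, giving trans-dimethyl ketone A4.
- In its favour: all absolute configuration comes from a catalyst, no auxiliary or chiral-pool reagent is consumed, the precursor needs no stereocontrol, and two stereocentres are set in one flask. On economy of chirality and on steps spent on stereocentres it is the better plan.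
- Against it here: the enone is an electron-rich aryl ketone of reduced electrophilicity; C8' lies one CH2 from the quaternary spiro carbon; zinc enolates alkylate sluggishly, so protonation or double methylation can intervene. A shortfall in enantioselectivity cannot be corrected by separating diastereomers, because no other stereocentre is present. C7 reduction, benzoylation and C4' oxidation still follow.
- Comparison: the chosen plan spends stoichiometric chirality (1 and 2), but each centre is fixed by a stereospecific or auxiliary-controlled event and errors show up as separable diastereomers at 4. The alternative would reveal a stereochemical failure only after the whole spiro framework is built. Step counts should be similar, and on the C7 carbinol the two face the same kind of problem.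

Alternative 3: The cut is through C1–C7 and C2–C1' at once. Aryl iodide A5 and phenol thioester A6 (S-ethyl assumed; it carries C8 and C8') react under Pd(OAc)2, a triarylphosphine, norbornene and Cs2CO3. The aryl–norbornyl palladacycle is acylated at the ortho C–H position (C1–C7), norbornene is extruded, and the aryl palladium species is captured at the para carbon of the phenolate (C2–C1'), giving spirodienone ketone A7.
- In its favour: it is the most convergent of the four plans; ring B, the quaternary carbon and ring C in its final oxidation state form in one step, with no late oxidation of ring C. On convergence and on ring C it is the better plan, and A6 could take its stereocentres from the same chemistry as 6.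
- Against it here: acyl donor and terminating nucleophile are in one molecule, so acylation must precede termination and oligomerisation must be outrun. The terminating dearomatisation has to close a seven-membered ring. C8, α to the thioester and then to the ketone, can epimerise under carbonate at elevated temperature. Afterwards the C7 aryl ketone must be reduced from the right face in the presence of the dienone carbonyl.
- Comparison: the chosen plan is longer and must oxidise C5' after annulation. In return each bond formation belongs to a well-precedented reaction class, C7 is set before any dienone exists, and C8 is never adjacent to a ketone. The alternative trades that security for brevity.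

Key step: step 13

Remark 1: 19, 22 and 25 agree atom for atom with 30 (ring sizes, substituents, 7R, 8S, 8'R), so no structure needed correcting; 2 and 11 are taken as purchasable (2 is otherwise one step from ethyl (S)-lactate and Tf2O).
Remark 2: 17–19 and 23–29 are carried as mixtures of epimers at C1' (27 also at C5'); these centres are not stereogenic in 30.

## Steps

Step 1
Reactants: 1 (R)-4-benzyl-3-propionyloxazolidin-2-one; 2 ethyl (S)-2-{[(trifluoromethyl)sulfonyl]oxy}propanoate
Product: 4 ethyl (2S,3S)-4-[(4R)-4-benzyl-2-oxo-1,3-oxazolidin-3-yl]-2,3-dimethyl-4-oxobutanoate, via lithium enolate 3 (not isolated)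
Conditions: LiN(SiMe3)2, THF, −78 °C; then 2, −78 → −40 °C
Reagents that add atoms: none
Why: Alkylation of an N-acyloxazolidinone enolate by an α-triflyloxy ester (SN2): the chelated Z-enolate 3 is attacked on the face away from the benzyl group, making the imide α-carbon (future C8') S, and inversion at the lactate carbon makes the future C8 S. The carbonyl-activated secondary triflate reacts at −78 °C, below the range where elimination or epimerisation matter.

Step 2
Reactants: 4 ethyl (2S,3S)-4-[(4R)-4-benzyl-2-oxo-1,3-oxazolidin-3-yl]-2,3-dimethyl-4-oxobutanoate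
Product: 6 (3S,4S)-3,4-dimethyloxolan-2-one, via hydroxy ester 5 (not isolated)
Conditions: NaBH4, THF/H2O, 0 °C → rt; then TsOH·H2O (cat.), CH2Cl2, rt
Reagents that add atoms: none
Why: NaBH4 in wet THF reduces the N-acyloxazolidinone to the primary alcohol and leaves the ethyl ester (reductive auxiliary removal). The γ-hydroxy ester 5 then lactonises under acid, which differentiates the two ends of the C4 unit; no stereocentre is touched.

Step 3
Reactants: 6 (3S,4S)-3,4-dimethyloxolan-2-one
Product: 8 ethyl (2S,3S)-4-iodo-2,3-dimethylbutanoate, via silyl ester 7 (not isolated)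
Conditions: Me3SiI, CH2Cl2, rt; then EtOH, rt
Reagents that add atoms: iodotrimethylsilane, C[Si](C)(C)I; ethanol, CCO
Why: Silyl iodide cleavage of a lactone: O-silylation activates the ring and iodide opens it by SN2 at the primary O–CH2 carbon (future C7'). Ethanolysis of silyl ester 7 under the acid formed gives the ethyl ester; neither stereocentre is involved.

Step 4
Reactants: 8 ethyl (2S,3S)-4-iodo-2,3-dimethylbutanoate
Product: 9 ethyl (2S,3R)-2,3-dimethylhex-5-enoate
Conditions: CH2=CHMgBr, CuI (10 mol%), THF, −40 → −20 °C
Reagents that add atoms: vinylmagnesium bromide, C=C[Mg]Br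
Why: Copper-catalysed sp3–sp2 coupling of a primary alkyl iodide with a vinyl Grignard reagent. At −40 °C displacement by the organocopper species is much faster than addition to, or enolisation of, the α-branched ester, so C8 keeps its configuration (the descriptor at C3 changes only through CIP priorities).

Step 5
Reactants: 9 ethyl (2S,3R)-2,3-dimethylhex-5-enoate
Product: 10 (2S,3R)-2,3-dimethylhex-5-enal
Conditions: iBu2AlH (1.05 equiv), CH2Cl2, −78 °C; MeOH, then aq. potassium sodium tartrate
Reagents that add atoms: none
Why: Partial reduction of an ester with iBu2AlH at −78 °C, where the tetrahedral aluminium hemiacetal persists until hydrolysis. The conditions are non-basic, so the α-stereocentre is not epimerised; the volatile aldehyde is used at once.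

Step 6
Reactants: 11 5-iodo-1,2,3-trimethoxybenzene
Product: 12 2-bromo-1-iodo-3,4,5-trimethoxybenzene
Conditions: NBS, MeCN, 0 °C → rt
Reagents that add atoms: N-bromosuccinimide, O=C1CCC(=O)N1Br
Why: Electrophilic aromatic bromination at the free position ortho to one methoxy and para to another, by far the most activated site. This places Br on the future C2 and leaves I on the future C1.

Step 7
Reactants: 12 2-bromo-1-iodo-3,4,5-trimethoxybenzene; 10 (2S,3R)-2,3-dimethylhex-5-enal
Product: 15 (1R,2S,3R)-1-(2-bromo-3,4,5-trimethoxyphenyl)-2,3-dimethylhex-5-en-1-yl benzoate, via aryl Grignard reagent 13 (not isolated), via magnesium alkoxide 14 (not isolated)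
Conditions: iPrMgCl·LiCl, THF, −20 °C; then 10, −78 → −20 °C; then BzCl, DMAP (cat.), −20 °C → rt
Reagents that add atoms: benzoyl chloride, O=C(Cl)c1ccccc1
Why: Iodine–magnesium exchange is selective for C–I over C–Br and gives 13, which does not lose MgBrCl to an aryne at this temperature. Felkin–Anh addition to the α-methyl aldehyde (nucleophile anti to the branched C3 substituent, passing the α-hydrogen) should favour the 1,2-syn (1R) alkoxide 14, which is acylated in the same flask. The minor C7 epimer is to be removed by chromatography of 15.

Step 8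
Reactants: 15 (1R,2S,3R)-1-(2-bromo-3,4,5-trimethoxyphenyl)-2,3-dimethylhex-5-en-1-yl benzoate
Product: 16 (5R,6S,7R)-1,2,3-trimethoxy-6,7-dimethyl-9-methylidene-6,7,8,9-tetrahydro-5H-benzo[7]annulen-5-yl benzoate
Conditions: Pd2(dba)3 (5 mol%), P(tBu)3·HBF4 (12 mol%), Cy2NMe, dioxane, 80 °C
Reagents that add atoms: none
Why: Intramolecular Mizoroki–Heck reaction: oxidative addition of the aryl bromide to zerovalent palladium, 7-exo-trig carbopalladation at the internal alkene carbon (forming C2–C1') and β-hydride elimination from C1' give the exocyclic methylene. The bulky electron-rich phosphine serves the hindered, electron-rich bromide, and the amine base limits hydride re-addition and double-bond migration.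

Step 9
Reactants: 16 (5R,6S,7R)-1,2,3-trimethoxy-6,7-dimethyl-9-methylidene-6,7,8,9-tetrahydro-5H-benzo[7]annulen-5-yl benzoate
Product: 18 (5R,6S,7R)-9-(hydroxymethyl)-1,2,3-trimethoxy-6,7-dimethyl-6,7,8,9-tetrahydro-5H-benzo[7]annulen-5-yl benzoate (both C9 epimers), via alkylborane 17 (not isolated)
Conditions: 9-BBN, THF, 50 °C; then NaBO3·4H2O, THF/H2O, rt
Reagents that add atoms: sodium perborate, [Na+].[Na+].O[B-]1(O)OO[B-](O)(O)OO1
Why: Anti-Markovnikov hydroboration of a 1,1-disubstituted alkene with 9-BBN puts boron on the terminal carbon, and perborate oxidises the C–B bond without hydrolysing the benzoate. The new C1' stereocentre is formed without control, which is immaterial because it becomes the symmetric spiro carbon.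

Step 10
Reactants: 18 (5R,6S,7R)-9-(hydroxymethyl)-1,2,3-trimethoxy-6,7-dimethyl-6,7,8,9-tetrahydro-5H-benzo[7]annulen-5-yl benzoate
Product: 19 (5R,6S,7R)-9-formyl-1,2,3-trimethoxy-6,7-dimethyl-6,7,8,9-tetrahydro-5H-benzo[7]annulen-5-yl benzoate (both C9 epimers)
Conditions: Dess–Martin periodinane, NaHCO3, CH2Cl2, rt
Reagents that add atoms: none
Why: Dess–Martin oxidation of a primary alcohol to the aldehyde under buffered, non-basic conditions that leave the benzoate intact. The α-aryl aldehyde is used directly to avoid air oxidation.

Step 11
Reactants: 20 methoxyacetyl chloride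
Product: 21 N,2-dimethoxy-N-methylacetamide
Conditions: MeNH(OMe)·HCl, Et3N, CH2Cl2, 0 °C → rt
Reagents that add atoms: N,O-dimethylhydroxylamine hydrochloride, CNOC.Cl
Why: Acylation of N,O-dimethylhydroxylamine by an acid chloride (Weinreb amide formation).

Step 12
Reactants: 21 N,2-dimethoxy-N-methylacetamide
Product: 22 1-methoxybut-3-en-2-one
Conditions: CH2=CHMgBr, THF, −78 → 0 °C; inverse quench into cold 2 M HCl
Reagents that add atoms: vinylmagnesium bromide, C=C[Mg]Br
Why: Weinreb ketone synthesis: the chelated tetrahedral adduct stops at mono-addition, and the inverse acidic quench protonates the released hydroxylamine so that it cannot add to the vinyl ketone. 22 is kept cold in solution with a radical inhibitor and used promptly.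

Step 13
Reactants: 19 (5R,6S,7R)-9-formyl-1,2,3-trimethoxy-6,7-dimethyl-6,7,8,9-tetrahydro-5H-benzo[7]annulen-5-yl benzoate; 22 1-methoxybut-3-en-2-one
Product: 25 (7R,8S,9R)-2,3,3',4-tetramethoxy-7,8-dimethyl-4'-oxo-6,7,8,9-tetrahydrospiro[benzo[7]annulene-5,1'-cyclohex[2]en]-9-yl benzoate (both spiro epimers), via enamine 23 (not isolated), via keto aldehyde 24 (not isolated)
Conditions: pyrrolidine (1.2 equiv), 4 Å MS, PhMe, rt; then 22, 0 °C → rt; then AcOH/NaOAc/H2O, 70 °C
Reagents that add atoms: none
Why: Condensation of 19 with pyrrolidine gives enamine 23, in which C1' is the only possible nucleophilic carbon; its conjugate addition to the terminal carbon of 22 (Stork enamine Michael addition) forms C1'–C6' and the quaternary centre, and buffered hydrolysis releases keto aldehyde 24. The pyrrolidinium acetate then present enolises the methoxy ketone, and an intramolecular aldol condensation joins C3' to the formyl carbon C2', dehydration giving C2'=C3'. The closest known reaction type is the Robinson annulation of α,α-disubstituted (including α-aryl) aldehydes with methyl vinyl ketone through their enamines to 4,4-disubstituted cyclohexenones. Ring C closes in the 6-(enolexo)-exo-trig mode. The only new stereocentre is the spiro carbon C1'; it is not controlled and need not be, since both epimers of 25 converge on the symmetric dienone, while C7, C8 and C8' are remote from any enolisable position and stay untouched. The step needs regioselective enolisation and chemoselectivity: closure through C5' would give a cyclobutane, so ring size forces reaction through the methoxy-bearing and more acidic C3', and the amine–acetic acid medium spares the benzoate, which a hydroxide- or alkoxide-mediated annulation would not.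

Step 14
Reactants: 25 (7R,8S,9R)-2,3,3',4-tetramethoxy-7,8-dimethyl-4'-oxo-6,7,8,9-tetrahydrospiro[benzo[7]annulene-5,1'-cyclohex[2]en]-9-yl benzoate
Product: 27 (7R,8S,9R)-5'-hydroxy-2,3,3',4-tetramethoxy-7,8-dimethyl-4'-oxo-6,7,8,9-tetrahydrospiro[benzo[7]annulene-5,1'-cyclohex[2]en]-9-yl benzoate (epimers at C1' and C5'), via potassium dienolate 26 (not isolated)
Conditions: KN(SiMe3)2, THF, −78 °C; then 2-(phenylsulfonyl)-3-phenyloxaziridine, −78 °C; AcOH quench
Reagents that add atoms: 2-(phenylsulfonyl)-3-phenyloxaziridine, O=S(=O)(c1ccccc1)N1OC1c1ccccc1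
Why: Deprotonation can occur only at C5' (C3' and C1' carry no hydrogen), and the cross-conjugated dienolate 26 is hydroxylated at C5' by the N-sulfonyloxaziridine (Davis oxidation). The hindered benzoate tolerates the non-nucleophilic amide base at −78 °C, and the new C5' stereocentre is erased in the next step.

Step 15
Reactants: 27 (7R,8S,9R)-5'-hydroxy-2,3,3',4-tetramethoxy-7,8-dimethyl-4'-oxo-6,7,8,9-tetrahydrospiro[benzo[7]annulene-5,1'-cyclohex[2]en]-9-yl benzoate
Product: 29 (7R,8S,9R)-5'-hydroxy-2,3,3',4-tetramethoxy-7,8-dimethyl-4'-oxo-6,7,8,9-tetrahydrospiro[benzo[7]annulene-5,1'-cyclohexa[2,5]dien]-9-yl benzoate, via 1,2-diketone 28 (not isolated)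
Conditions: (COCl)2, DMSO, CH2Cl2, −78 °C; then Et3N, −78 → 0 °C
Reagents that add atoms: none
Why: Swern oxidation of the acyloin gives the 1,2-diketone 28, which enolises towards C6' (its only α-hydrogens) to the conjugated diosphenol 29 under the amine base.

Step 16
Reactants: 29 (7R,8S,9R)-5'-hydroxy-2,3,3',4-tetramethoxy-7,8-dimethyl-4'-oxo-6,7,8,9-tetrahydrospiro[benzo[7]annulene-5,1'-cyclohexa[2,5]dien]-9-yl benzoate
Product: 30 (7R,8S,9R)-2,3,3',4,5'-pentamethoxy-7,8-dimethyl-4'-oxo-6,7,8,9-tetrahydrospiro[benzo[7]annulene-5,1'-cyclohexa[2,5]dien]-9-yl benzoate (CNP0201356.1)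
Conditions: MeI, K2CO3, acetone, rt
Reagents that add atoms: iodomethane, CI
Why: O-Alkylation of the acidic diosphenol with a weak base; the carbon terminus of the ambident anion (C6') is shielded by the adjacent spiro centre, so methylation goes to oxygen. The product is the symmetric 2,6-dimethoxydienone, in which C1' is no longer stereogenic and 7R, 8S, 8'R are unchanged.

## Compound list

1 | (R)-4-benzyl-3-propionyloxazolidin-2-one | CCC(=O)N1[C@H](Cc2ccccc2)COC1=O | starting material
2 | ethyl (S)-2-{[(trifluoromethyl)sulfonyl]oxy}propanoate | C[C@H](OS(=O)(=O)C(F)(F)F)C(=O)OCC | starting material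
3 | lithium (Z)-1-[(4R)-4-benzyl-2-oxo-1,3-oxazolidin-3-yl]prop-1-en-1-olate | C/C=C(\O[Li])N1[C@H](Cc2ccccc2)COC1=O | intermediate
4 | ethyl (2S,3S)-4-[(4R)-4-benzyl-2-oxo-1,3-oxazolidin-3-yl]-2,3-dimethyl-4-oxobutanoate | CCOC(=O)[C@@H](C)[C@H](C)C(=O)N1[C@H](Cc2ccccc2)COC1=O | intermediate
5 | ethyl (2S,3S)-4-hydroxy-2,3-dimethylbutanoate | CCOC(=O)[C@@H](C)[C@H](C)CO | intermediate
6 | (3S,4S)-3,4-dimethyloxolan-2-one | O=C1[C@@H](C)[C@H](C)CO1 | intermediate
7 | trimethylsilyl (2S,3S)-4-iodo-2,3-dimethylbutanoate | C[Si](C)(C)OC(=O)[C@@H](C)[C@H](C)CI | intermediate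
8 | ethyl (2S,3S)-4-iodo-2,3-dimethylbutanoate | CCOC(=O)[C@@H](C)[C@H](C)CI | intermediate
9 | ethyl (2S,3R)-2,3-dimethylhex-5-enoate | CCOC(=O)[C@@H](C)[C@H](C)CC=C | intermediate
10 | (2S,3R)-2,3-dimethylhex-5-enal | C=CC[C@@H](C)[C@H](C)C=O | intermediate
11 | 5-iodo-1,2,3-trimethoxybenzene | COc1cc(I)cc(OC)c1OC | starting material
12 | 2-bromo-1-iodo-3,4,5-trimethoxybenzene | COc1cc(I)c(Br)c(OC)c1OC | intermediate
13 | (2-bromo-3,4,5-trimethoxyphenyl)magnesium chloride | COc1cc([Mg]Cl)c(Br)c(OC)c1OC | intermediate
14 | chloromagnesium (1R,2S,3R)-1-(2-bromo-3,4,5-trimethoxyphenyl)-2,3-dimethylhex-5-en-1-olate | C=CC[C@@H](C)[C@H](C)[C@@H](O[Mg]Cl)c1cc(OC)c(OC)c(OC)c1Br | intermediate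
15 | (1R,2S,3R)-1-(2-bromo-3,4,5-trimethoxyphenyl)-2,3-dimethylhex-5-en-1-yl benzoate | C=CC[C@@H](C)[C@H](C)[C@@H](OC(=O)c1ccccc1)c1cc(OC)c(OC)c(OC)c1Br | intermediate
16 | (5R,6S,7R)-1,2,3-trimethoxy-6,7-dimethyl-9-methylidene-6,7,8,9-tetrahydro-5H-benzo[7]annulen-5-yl benzoate | C=C1C[C@@H](C)[C@H](C)[C@@H](OC(=O)c2ccccc2)c2cc(OC)c(OC)c(OC)c21 | intermediate
17 | (5R,6S,7R)-9-[(9-borabicyclo[3.3.1]nonan-9-yl)methyl]-1,2,3-trimethoxy-6,7-dimethyl-6,7,8,9-tetrahydro-5H-benzo[7]annulen-5-yl benzoate (both C9 epimers) | C(B1C2CCCC1CCC2)C1C[C@@H](C)[C@H](C)[C@@H](OC(=O)c2ccccc2)c2cc(OC)c(OC)c(OC)c21 | intermediate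
18 | (5R,6S,7R)-9-(hydroxymethyl)-1,2,3-trimethoxy-6,7-dimethyl-6,7,8,9-tetrahydro-5H-benzo[7]annulen-5-yl benzoate (both C9 epimers) | OCC1C[C@@H](C)[C@H](C)[C@@H](OC(=O)c2ccccc2)c2cc(OC)c(OC)c(OC)c21 | intermediate
19 | (5R,6S,7R)-9-formyl-1,2,3-trimethoxy-6,7-dimethyl-6,7,8,9-tetrahydro-5H-benzo[7]annulen-5-yl benzoate (both C9 epimers) | O=CC1C[C@@H](C)[C@H](C)[C@@H](OC(=O)c2ccccc2)c2cc(OC)c(OC)c(OC)c21 | intermediate
20 | methoxyacetyl chloride | COCC(=O)Cl | starting material
21 | N,2-dimethoxy-N-methylacetamide | COCC(=O)N(C)OC | intermediate
22 | 1-methoxybut-3-en-2-one | COCC(=O)C=C | intermediate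
23 | (5R,6S,7R)-1,2,3-trimethoxy-6,7-dimethyl-9-[(pyrrolidin-1-yl)methylidene]-6,7,8,9-tetrahydro-5H-benzo[7]annulen-5-yl benzoate | C(=C1C[C@@H](C)[C@H](C)[C@@H](OC(=O)c2ccccc2)c2cc(OC)c(OC)c(OC)c21)N1CCCC1 | intermediate
24 | (5R,6S,7R)-9-formyl-1,2,3-trimethoxy-9-(4-methoxy-3-oxobutyl)-6,7-dimethyl-6,7,8,9-tetrahydro-5H-benzo[7]annulen-5-yl benzoate (both C9 epimers) | COCC(=O)CCC1(C=O)C[C@@H](C)[C@H](C)[C@@H](OC(=O)c2ccccc2)c2cc(OC)c(OC)c(OC)c21 | intermediate
25 | (7R,8S,9R)-2,3,3',4-tetramethoxy-7,8-dimethyl-4'-oxo-6,7,8,9-tetrahydrospiro[benzo[7]annulene-5,1'-cyclohex[2]en]-9-yl benzoate (both spiro epimers) | COC1=CC2(CCC1=O)C[C@@H](C)[C@H](C)[C@@H](OC(=O)c1ccccc1)c1cc(OC)c(OC)c(OC)c12 | intermediate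
26 | potassium dienolate of 25 (O–K on C4', C4'=C5') | COC1=CC2(CC=C1O[K])C[C@@H](C)[C@H](C)[C@@H](OC(=O)c1ccccc1)c1cc(OC)c(OC)c(OC)c12 | intermediate
27 | (7R,8S,9R)-5'-hydroxy-2,3,3',4-tetramethoxy-7,8-dimethyl-4'-oxo-6,7,8,9-tetrahydrospiro[benzo[7]annulene-5,1'-cyclohex[2]en]-9-yl benzoate (epimers at C1' and C5') | COC1=CC2(CC(O)C1=O)C[C@@H](C)[C@H](C)[C@@H](OC(=O)c1ccccc1)c1cc(OC)c(OC)c(OC)c12 | intermediate
28 | (7R,8S,9R)-2,3,3',4-tetramethoxy-7,8-dimethyl-4',5'-dioxo-6,7,8,9-tetrahydrospiro[benzo[7]annulene-5,1'-cyclohex[2]en]-9-yl benzoate | COC1=CC2(CC(=O)C1=O)C[C@@H](C)[C@H](C)[C@@H](OC(=O)c1ccccc1)c1cc(OC)c(OC)c(OC)c12 | intermediate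
29 | (7R,8S,9R)-5'-hydroxy-2,3,3',4-tetramethoxy-7,8-dimethyl-4'-oxo-6,7,8,9-tetrahydrospiro[benzo[7]annulene-5,1'-cyclohexa[2,5]dien]-9-yl benzoate | COC1=CC2(C=C(O)C1=O)C[C@@H](C)[C@H](C)[C@@H](OC(=O)c1ccccc1)c1cc(OC)c(OC)c(OC)c12 | intermediate
30 | (7R,8S,9R)-2,3,3',4,5'-pentamethoxy-7,8-dimethyl-4'-oxo-6,7,8,9-tetrahydrospiro[benzo[7]annulene-5,1'-cyclohexa[2,5]dien]-9-yl benzoate | COC1=CC2(C=C(OC)C1=O)C[C@@H](C)[C@H](C)[C@@H](OC(=O)c1ccccc1)c1cc(OC)c(OC)c(OC)c12 | target

## Step count and least certain steps

Total steps: 16. Longest linear sequence: 13 steps (steps 1–5, 7–10, 13–16).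

Step 13 (key step). Most likely failure: conjugate addition at the congested C1' (benzylic to an arene with an ortho methoxy group) may be slow enough that polymerisation of the vinyl ketone and reversible amine addition to it outrun C–C bond formation; slow aldol closure onto the neopentyl aldehyde or aminolysis of the benzoate are lesser risks. Fallback, setting out from 19: silylate to the tert-butyldimethylsilyl enol ether F1 (TBSOTf, Et3N, CH2Cl2), combine F1 with 22 in a Lewis-acid-promoted Mukaiyama–Michael addition (Sc(OTf)3, CH2Cl2, −40 °C, aqueous work-up) to obtain 24 as an isolated compound, and cyclise it with pyrrolidinium acetate in toluene. The route is rejoined at 24 and continues to 25.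

Step 8. Most likely failure: sluggish oxidative addition at the doubly ortho-substituted, electron-rich bromide; competing 8-endo closure; migration of the exocyclic double bond into ring B by hydride re-addition (which would put a methyl group on C1'); or ionisation of the benzylic benzoate by zerovalent palladium. Fallback, setting out from 15: hydroborate and oxidise the terminal alkene first (9-BBN; NaBO3·4H2O) to primary alcohol F2, oxidise it (Dess–Martin periodinane) to aldehyde F3, and close ring B by palladium-catalysed intramolecular α-arylation of the aldehyde at C1' (Pd(OAc)2, rac-BINAP, Cs2CO3, dioxane, 80 °C). This gives 19 directly, where the route is rejoined.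

Step 7. Most likely failure: insufficient facial selectivity in the addition to the α-methyl aldehyde (Felkin–Anh control with a methyl/branched-alkyl pair is only moderate), aryne formation from 13 on warming, or enolisation of 10. Fallback, setting out from 10 and 13: quench with NH4Cl instead of benzoyl chloride to obtain carbinol F4 as a mixture of C7 epimers, oxidise to aryl ketone F5 (Dess–Martin periodinane), and reduce under catalyst control (Corey–Bakshi–Shibata reduction, 2-methyl-CBS-oxazaborolidine, BH3·SMe2). The catalyst is used as whichever enantiomer leads to the 1R carbinol F6, though it has to override the ketone's own Felkin preference. Benzoylation of F6 (BzCl, pyridine, DMAP) returns to 15.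

Step 14. Most likely failure: incomplete enolisation or attack of the base on the benzoate, addition of the dienolate to the sulfonimine by-product, or over-oxidation. Fallback, setting out from 25: soft enolisation to the triethylsilyl dienol ether F7 (Et3SiOTf, Et3N, CH2Cl2), then Rubottom oxidation (dimethyldioxirane, acetone, −78 °C; aqueous citric acid) to 27, where the route is rejoined. Its own weak point is epoxidation of the C2'=C3' methyl enol ether instead of the less hindered C4'=C5' silyl enol ether.

Step 4. Most likely failure: enolisation of the ester by the Grignard reagent (epimerisation at C2, or closure to a cyclopropane by displacement of iodide), or addition to the ester carbonyl. Fallback, setting out from 8: reverse the polarity by zinc insertion (Zn dust, LiCl, THF) to the alkylzinc iodide F8 and couple it with vinyl bromide under Pd(PPh3)4 (Negishi coupling) to return to 9.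

## Further compounds

F1 | step 13 | (5R,6S,7R)-9-{[(tert-butyldimethylsilyl)oxy]methylidene}-1,2,3-trimethoxy-6,7-dimethyl-6,7,8,9-tetrahydro-5H-benzo[7]annulen-5-yl benzoate | CC(C)(C)[Si](C)(C)OC=C1C[C@@H](C)[C@H](C)[C@@H](OC(=O)c2ccccc2)c2cc(OC)c(OC)c(OC)c21
F2 | step 8 | (1R,2S,3R)-1-(2-bromo-3,4,5-trimethoxyphenyl)-6-hydroxy-2,3-dimethylhexyl benzoate | OCCC[C@@H](C)[C@H](C)[C@@H](OC(=O)c1ccccc1)c1cc(OC)c(OC)c(OC)c1Br
F3 | step 8 | (1R,2S,3R)-1-(2-bromo-3,4,5-trimethoxyphenyl)-2,3-dimethyl-6-oxohexyl benzoate | O=CCC[C@@H](C)[C@H](C)[C@@H](OC(=O)c1ccccc1)c1cc(OC)c(OC)c(OC)c1Br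
F4 | step 7 | (2S,3R)-1-(2-bromo-3,4,5-trimethoxyphenyl)-2,3-dimethylhex-5-en-1-ol (both C1 epimers) | C=CC[C@@H](C)[C@H](C)C(O)c1cc(OC)c(OC)c(OC)c1Br
F5 | step 7 | (2S,3R)-1-(2-bromo-3,4,5-trimethoxyphenyl)-2,3-dimethylhex-5-en-1-one | C=CC[C@@H](C)[C@H](C)C(=O)c1cc(OC)c(OC)c(OC)c1Br
F6 | step 7 | (1R,2S,3R)-1-(2-bromo-3,4,5-trimethoxyphenyl)-2,3-dimethylhex-5-en-1-ol | C=CC[C@@H](C)[C@H](C)[C@@H](O)c1cc(OC)c(OC)c(OC)c1Br
F7 | step 14 | (7R,8S,9R)-2,3,3',4-tetramethoxy-7,8-dimethyl-4'-[(triethylsilyl)oxy]-6,7,8,9-tetrahydrospiro[benzo[7]annulene-5,1'-cyclohexa[2,4]dien]-9-yl benzoate | COC1=CC2(CC=C1O[Si](CC)(CC)CC)C[C@@H](C)[C@H](C)[C@@H](OC(=O)c1ccccc1)c1cc(OC)c(OC)c(OC)c12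
F8 | step 4 | [(2S,3S)-4-ethoxy-2,3-dimethyl-4-oxobutyl](iodo)zinc | CCOC(=O)[C@@H](C)[C@H](C)C[Zn]I
A1 | alternative 1 | 2-{3,5-dimethoxy-1-[(2R)-2-methylbut-3-en-1-yl]cyclohexa-2,5-dien-1-yl}-3,4,5-trimethoxyphenyl trifluoromethanesulfonate | COC1=CC(C[C@@H](C)C=C)(C=C(OC)C1)c1c(OS(=O)(=O)C(F)(F)F)cc(OC)c(OC)c1OC
A2 | alternative 1 | (7R)-2,3,3',4,5'-pentamethoxy-7-methyl-8-methylidene-7,8-dihydrospiro[benzo[7]annulene-5,1'-cyclohexa[2,5]dien]-9(6H)-one | COC1=CC2(C=C(OC)C1)C[C@@H](C)C(=C)C(=O)c1cc(OC)c(OC)c(OC)c12
A3 | alternative 2 | 2,3,3',4,5'-pentamethoxyspiro[benzo[7]annulene-5,1'-cyclohexa[2,5]dien]-9(6H)-one | COC1=CC2(C=C(OC)C1)CC=CC(=O)c1cc(OC)c(OC)c(OC)c12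
A4 | alternative 2 | (7R,8S)-2,3,3',4,5'-pentamethoxy-7,8-dimethyl-7,8-dihydrospiro[benzo[7]annulene-5,1'-cyclohexa[2,5]dien]-9(6H)-one | COC1=CC2(C=C(OC)C1)C[C@@H](C)[C@H](C)C(=O)c1cc(OC)c(OC)c(OC)c12
A5 | alternative 3 | 1-iodo-2,3,4-trimethoxybenzene | COc1ccc(I)c(OC)c1OC
A6 | alternative 3 | S-ethyl (2S,3R)-4-(4-hydroxy-3,5-dimethoxyphenyl)-2,3-dimethylbutanethioate | CCSC(=O)[C@@H](C)[C@H](C)Cc1cc(OC)c(O)c(OC)c1
A7 | alternative 3 | (7R,8S)-2,3,3',4,5'-pentamethoxy-7,8-dimethyl-7,8-dihydrospiro[benzo[7]annulene-5,1'-cyclohexa[2,5]diene]-4',9(6H)-dione | COC1=CC2(C=C(OC)C1=O)C[C@@H](C)[C@H](C)C(=O)c1cc(OC)c(OC)c(OC)c12
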